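**Assumption:** the SMILES is read as (2E,4S,5R,7R,12S,13R), meaning C3 and C6 are cis on the oxirane (the epoxide of a 4Z-olefin) and C12-OH/C13-CH2OH are syn; the L-fructose-derived Shi ketone is taken as purchasable.

## Retrosynthetic overview

1. Both acids come from a C1 methyl ester and a C14 Evans imide (one final hydrolysis); the C13 CH2OH is carried as a TBS ether.
2. The oxirane, the only ring, is formed late, after all C–C bonds, by Shi epoxidation of the γ,δ-olefin of a (2E,4Z)-dienoate.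
3. C12–C13: Evans syn aldol of the C1–C12 dienoate aldehyde with an (R)-benzyloxazolidinone 3-silyloxypropanoyl imide.
4. C5–C6, C4=C5, C3–C4 and C2=C3: one-pot carbocupration of propyne by the C6–C12 alkylcopper, then syn addition to methyl but-2-ynoate.
5. C8–C9: Cu-catalysed Grignard coupling of (S)-1-bromo-3-chloro-2-methylpropane (source of C7) with a dioxolane-masked C9–C12 Grignard reagent.

## Route

**Step 1**
Reactants: 1 2-(3-chloropropyl)-1,3-dioxolane; 2 (S)-1-bromo-3-chloro-2-methylpropane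
Product: 4 2-[(5R)-6-chloro-5-methylhexyl]-1,3-dioxolane, via Grignard reagent 3 (not isolated)
Conditions: Mg, THF, reflux; then 2, Li2CuCl4 (3 mol %), THF, −10 °C → rt
Reagents that add atoms: none
Why: Li2CuCl4-catalysed (Kochi-type) sp3–sp3 Grignard coupling takes the primary bromide and leaves the chloride, and the C7 centre of 2 is untouched (S becomes R only by the priority change).

**Step 2**
Reactants: 4 2-[(5R)-6-chloro-5-methylhexyl]-1,3-dioxolane; 5 propyne; 6 methyl but-2-ynoate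
Product: 11 methyl (2E,4Z,7R)-11-(1,3-dioxolan-2-yl)-3,5,7-trimethylundeca-2,4-dienoate, via alkylmagnesium chloride 7 (not isolated), via alkylcopper 8 (not isolated), via (Z)-alkenylcopper 9 (not isolated), via 2-cuprio dienoate 10 (not isolated)
Conditions: Mg (BrCH2CH2Br-activated), Et2O, reflux; CuBr·SMe2, Et2O/Me2S, −45 °C; 5, −25 °C; then 6, THF, −78 → −30 °C; aq. NH4Cl
Reagents that add atoms: none
Why: Normant carbocupration adds the alkylcopper syn across propyne (alkyl to the internal carbon, Cu cis to it), which fixes 4Z, and the alkenylcopper then adds syn to the ynoate so that protonation gives the 2E-enoate.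

**Step 3**
Reactants: 11 methyl (2E,4Z,7R)-11-(1,3-dioxolan-2-yl)-3,5,7-trimethylundeca-2,4-dienoate
Product: 12 methyl (2E,4Z,7R)-3,5,7-trimethyl-12-oxododeca-2,4-dienoate
Conditions: 1 M HCl, THF, rt
Reagents that add atoms: water, O
Why: Acid-catalysed acetal hydrolysis unmasks the C12 aldehyde, and the dienoate is inert to dilute aqueous acid at rt.

**Step 4**
Reactants: 13 3-[(tert-butyldimethylsilyl)oxy]propanal
Product: 14 3-[(tert-butyldimethylsilyl)oxy]propanoic acid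
Conditions: NaClO2, NaH2PO4, 2-methylbut-2-ene, t-BuOH/H2O, 0 °C → rt
Reagents that add atoms: sodium chlorite, [Na+].[O-]Cl=O
Why: Pinnick oxidation converts the aldehyde to the acid under buffered conditions that keep the primary TBS ether.

**Step 5**
Reactants: 14 3-[(tert-butyldimethylsilyl)oxy]propanoic acid; 15 (4R)-4-benzyl-1,3-oxazolidin-2-one
Product: 17 (4R)-4-benzyl-3-{3-[(tert-butyldimethylsilyl)oxy]propanoyl}-1,3-oxazolidin-2-one, via mixed pivalic anhydride 16 (not isolated)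
Conditions: PivCl, Et3N, THF, −20 °C; then LiCl, 15, −20 °C → rt
Reagents that add atoms: none
Why: N-acylation of the oxazolidinone through the mixed pivalic anhydride (LiCl/Et3N) is the standard mild way to Evans imides.

**Step 6**
Reactants: 17 (4R)-4-benzyl-3-{3-[(tert-butyldimethylsilyl)oxy]propanoyl}-1,3-oxazolidin-2-one; 12 methyl (2E,4Z,7R)-3,5,7-trimethyl-12-oxododeca-2,4-dienoate
Product: 20 methyl (2E,4Z,7R,12S,13R)-14-[(4R)-4-benzyl-2-oxo-1,3-oxazolidin-3-yl]-13-{[(tert-butyldimethylsilyl)oxy]methyl}-12-hydroxy-3,5,7-trimethyl-14-oxotetradeca-2,4-dienoate, via boron (Z)-enolate 18 (not isolated), via boron aldolate 19 (not isolated)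
Conditions: Bu2BOTf, Et3N, CH2Cl2, −78 → 0 °C; 12, −78 → 0 °C; pH 7 buffer, MeOH, 30 % H2O2, 0 °C
Reagents that add atoms: none
Why: Evans syn aldol, in which the (Z)-boron enolate reacts through a Zimmerman–Traxler chair on the face away from the benzyl group of the (R)-auxiliary, sets 13R and 12S (syn), and the non-basic boron enolate should not expel the β-silyloxy group.

**Step 7**
Reactants: 20 (the aldol adduct of step 6)
Product: 21 methyl (2E,4S,5R,7R,12S,13R)-14-[(4R)-4-benzyl-2-oxo-1,3-oxazolidin-3-yl]-13-{[(tert-butyldimethylsilyl)oxy]methyl}-4,5-epoxy-12-hydroxy-3,5,7-trimethyl-14-oxotetradec-2-enoate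
Conditions: 1,2:4,5-di-O-isopropylidene-β-L-erythro-2,3-hexodiulo-2,6-pyranose (L-fructose-derived Shi ketone, 30 mol %), KHSO5 (as 2KHSO5·KHSO4·K2SO4), K2CO3, Bu4NHSO4, MeCN/dimethoxymethane/aq. Na2B4O7–Na2EDTA, 0 °C
Reagents that add atoms: potassium peroxymonosulfate, [K+].[O-]S(=O)(=O)OO
Why: Shi asymmetric epoxidation, in which the chiral dioxirane attacks only the electron-richer γ,δ-olefin (C2=C3 is deactivated by the ester), adds oxygen syn so C3/C6 stay cis, and by the spiro transition-state model the L-series ketone gives 4S,5R.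

**Step 8**
Reactants: 21 (the epoxide of step 7)
Product: 22 methyl (2E,4S,5R,7R,12S,13R)-14-[(4R)-4-benzyl-2-oxo-1,3-oxazolidin-3-yl]-4,5-epoxy-12-hydroxy-13-(hydroxymethyl)-3,5,7-trimethyl-14-oxotetradec-2-enoate
Conditions: HF·pyridine, pyridine, THF, 0 °C → rt
Reagents that add atoms: none
Why: Fluoride-mediated desilylation of the primary TBS ether under pyridine-buffered conditions leaves the trisubstituted oxirane and the imide intact.

**Step 9**
Reactants: 22 (the diol imide of step 8)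
Product: 25 (2E,4S,5R,7R,12S,13R)-4,5-epoxy-12-hydroxy-13-(hydroxymethyl)-3,5,7-trimethyltetradec-2-enedioic acid (target), via peroxy acid 23 (not isolated), via acid ester 24 (not isolated)
Conditions: LiOH, 30 % H2O2, THF/H2O, 0 °C; Na2SO3; then LiOH, THF/MeOH/H2O, rt; cold aq. NaHSO4 to pH 4
Reagents that add atoms: hydrogen peroxide, OO; lithium hydroxide, [Li+].[OH-]
Why: Hydroperoxide cleavage of the Evans imide (exocyclic attack, no epimerisation at C13) followed by saponification of the methyl ester frees both acids, and the oxirane is expected to tolerate base and the cold, brief acidification.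

## Compound list

1 | 2-(3-chloropropyl)-1,3-dioxolane | ClCCCC1OCCO1 | starting material
2 | (S)-1-bromo-3-chloro-2-methylpropane | ClC[C@H](C)CBr | starting material
3 | [3-(1,3-dioxolan-2-yl)propyl]magnesium chloride | Cl[Mg]CCCC1OCCO1 | intermediate (not isolated)
4 | 2-[(5R)-6-chloro-5-methylhexyl]-1,3-dioxolane | ClC[C@H](C)CCCCC1OCCO1 | intermediate
5 | propyne | CC#C | starting material
6 | methyl but-2-ynoate | CC#CC(=O)OC | starting material
7 | [(2R)-6-(1,3-dioxolan-2-yl)-2-methylhexyl]magnesium chloride | Cl[Mg]C[C@H](C)CCCCC1OCCO1 | intermediate (not isolated)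
8 | [(2R)-6-(1,3-dioxolan-2-yl)-2-methylhexyl]copper (MgBrCl complex) | [Cu]C[C@H](C)CCCCC1OCCO1 | intermediate (not isolated)
9 | [(1Z,4R)-8-(1,3-dioxolan-2-yl)-2,4-dimethyloct-1-en-1-yl]copper | [Cu]/C=C(/C)\C[C@H](C)CCCCC1OCCO1 | intermediate (not isolated)
10 | methyl (2Z,4Z,7R)-2-cuprio-11-(1,3-dioxolan-2-yl)-3,5,7-trimethylundeca-2,4-dienoate | COC(=O)/C([Cu])=C(\C)/C=C(/C)\C[C@H](C)CCCCC1OCCO1 | intermediate (not isolated)
11 | methyl (2E,4Z,7R)-11-(1,3-dioxolan-2-yl)-3,5,7-trimethylundeca-2,4-dienoate | COC(=O)/C=C(\C)/C=C(/C)\C[C@H](C)CCCCC1OCCO1 | intermediate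
12 | methyl (2E,4Z,7R)-3,5,7-trimethyl-12-oxododeca-2,4-dienoate | COC(=O)/C=C(\C)/C=C(/C)\C[C@H](C)CCCCC=O | intermediate
13 | 3-[(tert-butyldimethylsilyl)oxy]propanal | O=CCCO[Si](C)(C)C(C)(C)C | starting material
14 | 3-[(tert-butyldimethylsilyl)oxy]propanoic acid | OC(=O)CCO[Si](C)(C)C(C)(C)C | intermediate
15 | (4R)-4-benzyl-1,3-oxazolidin-2-one | O=C1OC[C@@H](Cc2ccccc2)N1 | starting material
16 | 3-[(tert-butyldimethylsilyl)oxy]propanoic pivalic anhydride | CC(C)(C)C(=O)OC(=O)CCO[Si](C)(C)C(C)(C)C | intermediate (not isolated)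
17 | (4R)-4-benzyl-3-{3-[(tert-butyldimethylsilyl)oxy]propanoyl}-1,3-oxazolidin-2-one | O=C1OC[C@@H](Cc2ccccc2)N1C(=O)CCO[Si](C)(C)C(C)(C)C | intermediate
18 | dibutylboron (Z)-enolate of 17 | CCCCB(CCCC)O/C(=C\CO[Si](C)(C)C(C)(C)C)N1[C@H](Cc2ccccc2)COC1=O | intermediate (not isolated)
19 | O12-dibutylboryl aldolate of 20 | COC(=O)/C=C(\C)/C=C(/C)\C[C@H](C)CCCC[C@H](OB(CCCC)CCCC)[C@@H](CO[Si](C)(C)C(C)(C)C)C(=O)N1[C@H](Cc2ccccc2)COC1=O | intermediate (not isolated)
20 | methyl (2E,4Z,7R,12S,13R)-14-[(4R)-4-benzyl-2-oxo-1,3-oxazolidin-3-yl]-13-{[(tert-butyldimethylsilyl)oxy]methyl}-12-hydroxy-3,5,7-trimethyl-14-oxotetradeca-2,4-dienoate | COC(=O)/C=C(\C)/C=C(/C)\C[C@H](C)CCCC[C@H](O)[C@@H](CO[Si](C)(C)C(C)(C)C)C(=O)N1[C@H](Cc2ccccc2)COC1=O | intermediate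
21 | methyl (2E,4S,5R,7R,12S,13R)-14-[(4R)-4-benzyl-2-oxo-1,3-oxazolidin-3-yl]-13-{[(tert-butyldimethylsilyl)oxy]methyl}-4,5-epoxy-12-hydroxy-3,5,7-trimethyl-14-oxotetradec-2-enoate | COC(=O)/C=C(\C)[C@@H]1O[C@]1(C)C[C@H](C)CCCC[C@H](O)[C@@H](CO[Si](C)(C)C(C)(C)C)C(=O)N2[C@H](Cc3ccccc3)COC2=O | intermediate
22 | methyl (2E,4S,5R,7R,12S,13R)-14-[(4R)-4-benzyl-2-oxo-1,3-oxazolidin-3-yl]-4,5-epoxy-12-hydroxy-13-(hydroxymethyl)-3,5,7-trimethyl-14-oxotetradec-2-enoate | COC(=O)/C=C(\C)[C@@H]1O[C@]1(C)C[C@H](C)CCCC[C@H](O)[C@@H](CO)C(=O)N2[C@H](Cc3ccccc3)COC2=O | intermediate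
23 | 14-peroxy acid of 24 (C1 methyl ester, C14 = C(=O)OOH) | COC(=O)/C=C(\C)[C@@H]1O[C@]1(C)C[C@H](C)CCCC[C@H](O)[C@@H](CO)C(=O)OO | intermediate (not isolated)
24 | (2E,4S,5R,7R,12S,13R)-4,5-epoxy-12-hydroxy-13-(hydroxymethyl)-3,5,7-trimethyltetradec-2-enedioic acid 1-methyl ester | COC(=O)/C=C(\C)[C@@H]1O[C@]1(C)C[C@H](C)CCCC[C@H](O)[C@@H](CO)C(=O)O | intermediate (not isolated)
25 | (2E,4S,5R,7R,12S,13R)-4,5-epoxy-12-hydroxy-13-(hydroxymethyl)-3,5,7-trimethyltetradec-2-enedioic acid | C/C(=C\C(=O)O)[C@@H]1O[C@]1(C)C[C@H](C)CCCC[C@H](O)[C@@H](CO)C(=O)O | target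

## Step count and risks

Total steps: 9. Longest linear sequence: 7 (steps 1, 2, 3, 6, 7, 8, 9); steps 4 and 5 make the aldol partner.

**Step 2 (most likely to fail).** The alkenylcopper may add sluggishly to the β-methyl ynoate, or the 2-cuprio ester may equilibrate and erode 2E; Grignard formation from the chloride in ether can also be slow. The fallback separates olefin construction from C3–C4 bond formation by a cross-coupling. It sets out from alkenylcopper 9 (made from 4 as in step 2) and comes back at 11. Compound 9 is quenched with I2 to give the vinyl iodide 2-[(5R,7Z)-8-iodo-5,7-dimethyloct-7-en-1-yl]-1,3-dioxolane F1. Separately, 6 is syn-hydroborated (B2pin2, CuCl, NaOtBu, Ph3P, MeOH) to methyl (2Z)-3-(4,4,5,5-tetramethyl-1,3,2-dioxaborolan-2-yl)but-2-enoate F2. Suzuki–Miyaura coupling of the two (Pd(PPh3)4, a zerovalent palladium catalyst, aq. K3PO4, THF, 50 °C) proceeds with retention at both partners and gives 11.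

**Step 7.** Face selectivity on this twisted, Z-configured trisubstituted diene is unproven, and the imide sees pH about 10. The fallback builds the oxirane by Sharpless epoxidation before the C2=C3 bond exists. It sets out from alkenylcopper 9 and comes back at 21.
- Carboxylation of 9 (CO2, cat. P(OEt)3, HMPA) gives (2Z,5R)-9-(1,3-dioxolan-2-yl)-3,5-dimethylnon-2-enoic acid F3.
- LiAlH4 reduction gives (2Z,5R)-9-(1,3-dioxolan-2-yl)-3,5-dimethylnon-2-en-1-ol F4.
- Epoxidation with Ti(OiPr)4, L-(+)-diethyl tartrate and t-BuOOH (4 Å sieves, CH2Cl2, −20 °C) gives {(2S,3R)-3-[(2R)-6-(1,3-dioxolan-2-yl)-2-methylhexyl]-3-methyloxiran-2-yl}methanol F5.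
- Dess–Martin oxidation gives (2R,3R)-3-[(2R)-6-(1,3-dioxolan-2-yl)-2-methylhexyl]-3-methyloxirane-2-carbaldehyde F6.
- MeMgBr (−78 °C) gives 1-{(2S,3R)-3-[(2R)-6-(1,3-dioxolan-2-yl)-2-methylhexyl]-3-methyloxiran-2-yl}ethan-1-ol F7 (both carbinol epimers).
- A second Dess–Martin oxidation gives 1-{(2R,3R)-3-[(2R)-6-(1,3-dioxolan-2-yl)-2-methylhexyl]-3-methyloxiran-2-yl}ethan-1-one F8.
- Horner–Wadsworth–Emmons olefination (trimethyl phosphonoacetate, NaH, THF) gives methyl (2E)-3-{(2S,3R)-3-[(2R)-6-(1,3-dioxolan-2-yl)-2-methylhexyl]-3-methyloxiran-2-yl}but-2-enoate F9.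
- Acetal cleavage with oxalic acid on wet silica gel gives methyl (2E)-3-{(2S,3R)-3-methyl-3-[(2R)-2-methyl-7-oxoheptyl]oxiran-2-yl}but-2-enoate F10.
- The Evans aldol of step 6 with 17 then gives 21.

**Step 9.** The vinyl oxirane and the β-hydroxy acid must survive the slow saponification of a β,β-disubstituted enoate. The fallback saponifies first and epoxidises last. It sets out from 20 and comes back at 25. LiOH/H2O2 followed by LiOH gives (2E,4Z,7R,12S,13R)-13-{[(tert-butyldimethylsilyl)oxy]methyl}-12-hydroxy-3,5,7-trimethyltetradeca-2,4-dienedioic acid F11. HF·pyridine then gives (2E,4Z,7R,12S,13R)-12-hydroxy-13-(hydroxymethyl)-3,5,7-trimethyltetradeca-2,4-dienedioic acid F12. The step 7 epoxidation, run on the dicarboxylate of F12 in the buffered aqueous MeCN medium, gives 25 after cold acidification to pH 4.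

## Further compounds

F1 | step 2 | 2-[(5R,7Z)-8-iodo-5,7-dimethyloct-7-en-1-yl]-1,3-dioxolane | I/C=C(/C)\C[C@H](C)CCCCC1OCCO1
F2 | step 2 | methyl (2Z)-3-(4,4,5,5-tetramethyl-1,3,2-dioxaborolan-2-yl)but-2-enoate | COC(=O)/C=C(\C)B1OC(C)(C)C(C)(C)O1
F3 | step 7 | (2Z,5R)-9-(1,3-dioxolan-2-yl)-3,5-dimethylnon-2-enoic acid | OC(=O)/C=C(/C)\C[C@H](C)CCCCC1OCCO1
F4 | step 7 | (2Z,5R)-9-(1,3-dioxolan-2-yl)-3,5-dimethylnon-2-en-1-ol | OC/C=C(/C)\C[C@H](C)CCCCC1OCCO1
F5 | step 7 | {(2S,3R)-3-[(2R)-6-(1,3-dioxolan-2-yl)-2-methylhexyl]-3-methyloxiran-2-yl}methanol | OC[C@@H]1O[C@]1(C)C[C@H](C)CCCCC2OCCO2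
F6 | step 7 | (2R,3R)-3-[(2R)-6-(1,3-dioxolan-2-yl)-2-methylhexyl]-3-methyloxirane-2-carbaldehyde | O=C[C@@H]1O[C@]1(C)C[C@H](C)CCCCC2OCCO2
F7 | step 7 | 1-{(2S,3R)-3-[(2R)-6-(1,3-dioxolan-2-yl)-2-methylhexyl]-3-methyloxiran-2-yl}ethan-1-ol (carbinol epimers) | CC(O)[C@@H]1O[C@]1(C)C[C@H](C)CCCCC2OCCO2
F8 | step 7 | 1-{(2R,3R)-3-[(2R)-6-(1,3-dioxolan-2-yl)-2-methylhexyl]-3-methyloxiran-2-yl}ethan-1-one | CC(=O)[C@@H]1O[C@]1(C)C[C@H](C)CCCCC2OCCO2
F9 | step 7 | methyl (2E)-3-{(2S,3R)-3-[(2R)-6-(1,3-dioxolan-2-yl)-2-methylhexyl]-3-methyloxiran-2-yl}but-2-enoate | COC(=O)/C=C(\C)[C@@H]1O[C@]1(C)C[C@H](C)CCCCC2OCCO2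
F10 | step 7 | methyl (2E)-3-{(2S,3R)-3-methyl-3-[(2R)-2-methyl-7-oxoheptyl]oxiran-2-yl}but-2-enoate | COC(=O)/C=C(\C)[C@@H]1O[C@]1(C)C[C@H](C)CCCCC=O
F11 | step 9 | (2E,4Z,7R,12S,13R)-13-{[(tert-butyldimethylsilyl)oxy]methyl}-12-hydroxy-3,5,7-trimethyltetradeca-2,4-dienedioic acid | OC(=O)/C=C(\C)/C=C(/C)\C[C@H](C)CCCC[C@H](O)[C@@H](CO[Si](C)(C)C(C)(C)C)C(=O)O
F12 | step 9 | (2E,4Z,7R,12S,13R)-12-hydroxy-13-(hydroxymethyl)-3,5,7-trimethyltetradeca-2,4-dienedioic acid | OC(=O)/C=C(\C)/C=C(/C)\C[C@H](C)CCCC[C@H](O)[C@@H](CO)C(=O)O
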